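**Retrosynthetic overview**

- Wailupemycin H ⇒ its penta-MOM ether ⇒ two C4(benzylic)–C6(pyranone) bonds. Each is made by nickel capture of a C4 benzylic radical on a symmetric bis(6-chloro-2-pyranon-3-yl)methane linchpin that already carries the CH2 bridge.
- Both carbocyclic halves come from one building block, an (S)-3-hydroxy-3-phenyl-1-tetralone brominated at C4. The first coupling is followed by dehydration and aromatisation to give the naphthalene half; the second coupling keeps the tetralone and sets C4 anti to the C3 phenyl group.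
- Tetralone ⇐ intramolecular enamine aldol of a 1,5-diketone (C2–C3 bond, sets C3) ⇐ carbonyl-assisted hydration of an o-alkynyl acetophenone ⇐ Sonogashira coupling ⇐ ortho-lithiation and acetylation of MOM-protected 3-bromophenol.
- Linchpin ⇐ self-condensation of two molecules of malonyl dichloride to 6-chloro-4-hydroxy-2-pyranone, 2:1 condensation with formaldehyde, MOM protection.
- Ring order: pyranones first, tetralone ring by aldol, naphthalene by aromatisation after the first coupling, the stereodefined tetralone attached last.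

Assumption: the quinine-derived amine of step 5 is taken to give the (S)-alcohol 11; the sense of induction is not known for this substrate, and the equally available quinidine-derived pseudo-enantiomer is used instead if one analytical run shows the opposite sense.

**Route**

Step 1
Reactants: 1 3-bromophenol
Product: 2 1-bromo-3-(methoxymethoxy)benzene
Conditions: MOMCl, i-Pr2NEt, CH2Cl2, 0 °C → rt
Reagents that add atoms: chloromethyl methyl ether (MOMCl), COCCl
Why: O-alkylation of the phenoxide (Williamson type) installs the MOM ether, which directs the lithiation of step 2 and protects the phenol through the brominating and radical steps.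

Step 2
Reactants: 2 1-bromo-3-(methoxymethoxy)benzene; 3 N-methoxy-N-methylacetamide
Product: 6 1-[2-bromo-6-(methoxymethoxy)phenyl]ethan-1-one, via [2-bromo-6-(methoxymethoxy)phenyl]lithium 4 (not isolated), via lithium hemiaminal alkoxide 5 (not isolated)
Conditions: LiN(i-Pr)2, THF, −78 °C; then 3, −78 °C; aq. NH4Cl
Reagents that add atoms: none
Why: Directed ortho-metalation at C2, acidified by both Br and OMOM (the amide base avoids Br/Li exchange and −78 °C suppresses aryne formation), followed by Weinreb ketone synthesis, which stops at the ketone through the chelated adduct 5.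

Step 3
Reactants: 6 1-[2-bromo-6-(methoxymethoxy)phenyl]ethan-1-one; 7 phenylacetylene
Product: 8 1-[2-(methoxymethoxy)-6-(phenylethynyl)phenyl]ethan-1-one
Conditions: PdCl2(PPh3)2 (3 mol%), CuI (5 mol%), Et3N, THF, 60 °C
Reagents that add atoms: none
Why: Sonogashira coupling of an aryl bromide activated by the ortho acetyl group.

Step 4
Reactants: 8 1-[2-(methoxymethoxy)-6-(phenylethynyl)phenyl]ethan-1-one
Product: 10 2-[2-acetyl-3-(methoxymethoxy)phenyl]-1-phenylethan-1-one, via 8-(methoxymethoxy)-1-methyl-3-phenyl-1H-isochromen-1-ol 9 (not isolated)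
Conditions: Ph3PAuCl (2 mol%), AgOTf (2 mol%), 1,4-dioxane/H2O 10:1, rt
Reagents that add atoms: water, O
Why: Gold-catalysed carbonyl-assisted alkyne hydration: 6-endo attack of the acetyl oxygen on the activated alkyne, water addition and opening of hemiketal 9 place the new carbonyl only on the phenyl-bearing carbon, giving the 1,5-diketone.

Step 5
Reactants: 10 2-[2-acetyl-3-(methoxymethoxy)phenyl]-1-phenylethan-1-one
Product: 11 (3S)-3-hydroxy-8-(methoxymethoxy)-3-phenyl-3,4-dihydronaphthalen-1(2H)-one
Conditions: 9-amino-9-deoxy-epi-quinine (20 mol%), TFA (40 mol%), toluene, 0 °C → rt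
Reagents that add atoms: none
Why: Proposed new method: the primary amine forms the enamine of the aryl methyl ketone (the benzyl ketone enamine cannot cyclise, as it would close a four-membered ring), and a 6-enolexo aldol onto the benzoyl carbonyl, which is held by a hydrogen bond to the protonated quinuclidine, sets the C3 carbinol centre on one face; the closest known reactions are cinchona-primary-amine-catalysed intramolecular aldolisations of diketones and proline-catalysed enolexo aldolisations onto aryl ketones that give tertiary alcohols, and the low temperature is meant to stop at the aldol before dehydration to the naphthol.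

Step 6
Reactants: 11 (3S)-3-hydroxy-8-(methoxymethoxy)-3-phenyl-3,4-dihydronaphthalen-1(2H)-one
Product: 12 (3S)-4-bromo-3-hydroxy-8-(methoxymethoxy)-3-phenyl-3,4-dihydronaphthalen-1(2H)-one (both C4 epimers)
Conditions: NBS (1.05 equiv), AIBN (5 mol%), NaHCO3 (solid), PhCF3, 75 °C, visible light
Reagents that add atoms: N-bromosuccinimide (NBS), O=C1CCC(=O)N1Br
Why: Wohl–Ziegler benzylic bromination at C4, the only benzylic C–H position (known for 1-tetralone); the C4 epimer ratio is irrelevant because C4 becomes a planar radical later, and the bromide has no β-hydrogen, so it cannot lose HBr.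

Step 7
Reactants: 13 malonyl dichloride (2 equiv)
Product: 16 6-chloro-4-hydroxy-2H-pyran-2-one, via 6-chloro-4-hydroxy-2-oxo-2H-pyran-3-carbonyl chloride 14 (not isolated), via 6-chloro-4-hydroxy-2-oxo-2H-pyran-3-carboxylic acid 15 (not isolated)
Conditions: neat, rt, 5 d (−2 HCl); then H2O, 1,4-dioxane, rt → 90 °C (−HCl, −CO2)
Reagents that add atoms: malonyl dichloride (second equivalent of 13), O=C(Cl)CC(=O)Cl; water, O
Why: Known self-condensation of malonyl dichloride, in which one molecule C-acylates a second (Claisen-type) and the chloro-enol oxygen lactonises onto an acid chloride to give the six-carbon pyranone 14, after which water turns the remaining acid chloride into the vinylogous β-keto acid 15 (this is where the water oxygen enters), which loses CO2 on warming to leave the five-carbon pyranone 16.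

Step 8
Reactants: 16 6-chloro-4-hydroxy-2H-pyran-2-one (2 equiv); 17 formaldehyde (as paraformaldehyde)
Product: 19 3,3'-methylenebis(6-chloro-4-hydroxy-2H-pyran-2-one), via 6-chloro-3-methylidene-2H-pyran-2,4(3H)-dione 18 (not isolated)
Conditions: (CH2O)n (0.5 equiv per 16), AcOH, 70 °C
Reagents that add atoms: 6-chloro-4-hydroxy-2H-pyran-2-one (second equivalent of 16), O=c1cc(O)cc(Cl)o1
Why: Knoevenagel condensation of one molecule of 16 with formaldehyde at its nucleophilic C3, then Michael addition of the second molecule of 16 to the methylidene dione 18 (the dicoumarol-type 2:1 condensation, losing one water); the amine-free acidic medium spares the C6–Cl bonds.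

Step 9
Reactants: 19 3,3'-methylenebis(6-chloro-4-hydroxy-2H-pyran-2-one)
Product: 20 3,3'-methylenebis[6-chloro-4-(methoxymethoxy)-2H-pyran-2-one]
Conditions: MOMCl (2.4 equiv), i-Pr2NEt, CH2Cl2, 0 °C
Reagents that add atoms: chloromethyl methyl ether (MOMCl), COCCl
Why: O-alkylation of the vinylogous acid with a hard electrophile (C3 is blocked) removes the acidic protons, which would otherwise quench the organonickel intermediates and deactivate the C6–Cl bonds.

Step 10
Reactants: 12 (3S)-4-bromo-3-hydroxy-8-(methoxymethoxy)-3-phenyl-3,4-dihydronaphthalen-1(2H)-one; 20 3,3'-methylenebis[6-chloro-4-(methoxymethoxy)-2H-pyran-2-one]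
Product: 21 6-chloro-3-({6-[(1S,2R)-2-hydroxy-5-(methoxymethoxy)-4-oxo-2-phenyl-1,2,3,4-tetrahydronaphthalen-1-yl]-4-(methoxymethoxy)-2-oxo-2H-pyran-3-yl}methyl)-4-(methoxymethoxy)-2H-pyran-2-one
Conditions: 20 (3 equiv), [Ir(dF(CF3)ppy)2(dtbbpy)]PF6 (1 mol%), NiCl2·glyme (10 mol%), dtbbpy (12 mol%), (Me3Si)3SiH (1.2 equiv), 2,6-lutidine (2 equiv), DME, blue LEDs, rt
Reagents that add atoms: none
Why: Proposed new method: the silyl radical abstracts bromine from 12, zerovalent nickel inserts into one C6–Cl bond (a doubly vinylogous acyl chloride), the divalent pyranonyl nickel chloride captures the C4 benzylic radical, and trivalent nickel reductively eliminates the C4–C6 bond; the closest known reaction is the silyl-radical-mediated nickel/photoredox cross-electrophile coupling of alkyl bromides with aryl halides, excess 20 (recovered) keeps the reaction at mono-coupling, and the configuration at C4 does not matter here because step 11 erases it.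

Step 11
Reactants: 21 the mono-coupled tetralone of step 10
Product: 24 3-({6-[4,5-bis(methoxymethoxy)-2-phenylnaphthalen-1-yl]-4-(methoxymethoxy)-2-oxo-2H-pyran-3-yl}methyl)-6-chloro-4-(methoxymethoxy)-2H-pyran-2-one, via dehydrated enone 22 (not isolated), via free naphthol 23 (not isolated)
Conditions: Burgess reagent (Et3N+SO2N−CO2Me), THF, 50 °C; then i-Pr2NEt, MOMCl, 0 °C → rt
Reagents that add atoms: chloromethyl methyl ether (MOMCl), COCCl
Why: Burgess syn-elimination of the tertiary alcohol toward C2 gives enone 22, whose doubly activated C4–H shifts to oxygen to give the aromatic naphthol 23 (driving force: aromatisation), and capping in the same pot keeps the electron-rich naphthol from quenching the photocatalyst in step 12; these neutral conditions leave the MOM groups and the second C6–Cl untouched.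

Step 12
Reactants: 24 the chloro naphthalene half of step 11; 12 (3S)-4-bromo-3-hydroxy-8-(methoxymethoxy)-3-phenyl-3,4-dihydronaphthalen-1(2H)-one
Product: 25 6-[4,5-bis(methoxymethoxy)-2-phenylnaphthalen-1-yl]-3-({6-[(1S,2R)-2-hydroxy-5-(methoxymethoxy)-4-oxo-2-phenyl-1,2,3,4-tetrahydronaphthalen-1-yl]-4-(methoxymethoxy)-2-oxo-2H-pyran-3-yl}methyl)-4-(methoxymethoxy)-2H-pyran-2-one
Conditions: 12 (1.5 equiv), [Ir(dF(CF3)ppy)2(dtbbpy)]PF6 (1 mol%), NiCl2·glyme (10 mol%), dtbbpy (12 mol%), (Me3Si)3SiH (1.5 equiv), 2,6-lutidine (2 equiv), DME, blue LEDs, rt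
Reagents that add atoms: none
Why: Proposed new method: the same radical cross-electrophile coupling as step 10 (closest known reaction: silyl-radical-mediated nickel/photoredox coupling of alkyl bromides with aryl halides), in which both C4 epimers of 12 converge on one planar benzylic radical and the bulky pyranonyl nickel species is expected to bond on the face anti to the geminal C3 phenyl (the hydroxyl face), giving the (S) centre with pyranone cis to OH and trans to Ph, while the (R) carbinol centre is untouched; the minor C4 epimer is removed by chromatography.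

Step 13
Reactants: 25 the penta-MOM ether of step 12
Product: 26 wailupemycin H, 6-(4,5-dihydroxy-2-phenylnaphthalen-1-yl)-3-({6-[(1S,2R)-2,5-dihydroxy-4-oxo-2-phenyl-1,2,3,4-tetrahydronaphthalen-1-yl]-4-hydroxy-2-oxo-2H-pyran-3-yl}methyl)-4-hydroxy-2H-pyran-2-one
Conditions: 2 M aq. HCl/MeOH/THF 1:4:2, 30 °C
Reagents that add atoms: none
Why: Acid hydrolysis of the five MOM acetals (the two vinylogous-ester MOMs and the MOM peri to the ketone cleave fastest, the naphthalene MOMs last); dilute aqueous acid near room temperature is chosen to leave the tertiary β-hydroxy ketone intact, and no stereocentre is touched.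

**Compound list**

1 | 3-bromophenol | Oc1cccc(Br)c1 | starting material
2 | 1-bromo-3-(methoxymethoxy)benzene | COCOc1cccc(Br)c1 | intermediate
3 | N-methoxy-N-methylacetamide | CC(=O)N(C)OC | starting material
4 | [2-bromo-6-(methoxymethoxy)phenyl]lithium | [Li]c1c(Br)cccc1OCOC | intermediate
5 | lithium 1-[2-bromo-6-(methoxymethoxy)phenyl]-1-[methoxy(methyl)amino]ethan-1-olate | CC(O[Li])(N(C)OC)c1c(Br)cccc1OCOC | intermediate
6 | 1-[2-bromo-6-(methoxymethoxy)phenyl]ethan-1-one | CC(=O)c1c(Br)cccc1OCOC | intermediate
7 | phenylacetylene | C#Cc1ccccc1 | starting material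
8 | 1-[2-(methoxymethoxy)-6-(phenylethynyl)phenyl]ethan-1-one | CC(=O)c1c(OCOC)cccc1C#Cc1ccccc1 | intermediate
9 | 8-(methoxymethoxy)-1-methyl-3-phenyl-1H-isochromen-1-ol | CC1(O)OC(c2ccccc2)=Cc2cccc(OCOC)c21 | intermediate
10 | 2-[2-acetyl-3-(methoxymethoxy)phenyl]-1-phenylethan-1-one | CC(=O)c1c(OCOC)cccc1CC(=O)c1ccccc1 | intermediate
11 | (3S)-3-hydroxy-8-(methoxymethoxy)-3-phenyl-3,4-dihydronaphthalen-1(2H)-one | O=C1C[C@](O)(c2ccccc2)Cc2cccc(OCOC)c21 | intermediate
12 | (3S)-4-bromo-3-hydroxy-8-(methoxymethoxy)-3-phenyl-3,4-dihydronaphthalen-1(2H)-one (C4 epimers) | O=C1C[C@](O)(c2ccccc2)C(Br)c2cccc(OCOC)c21 | intermediate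
13 | malonyl dichloride | O=C(Cl)CC(=O)Cl | starting material
14 | 6-chloro-4-hydroxy-2-oxo-2H-pyran-3-carbonyl chloride | O=C(Cl)c1c(O)cc(Cl)oc1=O | intermediate
15 | 6-chloro-4-hydroxy-2-oxo-2H-pyran-3-carboxylic acid | OC(=O)c1c(O)cc(Cl)oc1=O | intermediate
16 | 6-chloro-4-hydroxy-2H-pyran-2-one | O=c1cc(O)cc(Cl)o1 | intermediate
17 | formaldehyde | C=O | starting material
18 | 6-chloro-3-methylidene-2H-pyran-2,4(3H)-dione | C=C1C(=O)C=C(Cl)OC1=O | intermediate
19 | 3,3'-methylenebis(6-chloro-4-hydroxy-2H-pyran-2-one) | O=c1oc(Cl)cc(O)c1Cc1c(O)cc(Cl)oc1=O | intermediate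
20 | 3,3'-methylenebis[6-chloro-4-(methoxymethoxy)-2H-pyran-2-one] | COCOc1cc(Cl)oc(=O)c1Cc1c(OCOC)cc(Cl)oc1=O | intermediate
21 | 6-chloro-3-({6-[(1S,2R)-2-hydroxy-5-(methoxymethoxy)-4-oxo-2-phenyl-1,2,3,4-tetrahydronaphthalen-1-yl]-4-(methoxymethoxy)-2-oxo-2H-pyran-3-yl}methyl)-4-(methoxymethoxy)-2H-pyran-2-one | O=C1C[C@](O)(c2ccccc2)[C@@H](c2cc(OCOC)c(Cc3c(OCOC)cc(Cl)oc3=O)c(=O)o2)c2cccc(OCOC)c21 | intermediate
22 | 6-chloro-3-({4-(methoxymethoxy)-6-[5-(methoxymethoxy)-4-oxo-2-phenyl-1,4-dihydronaphthalen-1-yl]-2-oxo-2H-pyran-3-yl}methyl)-4-(methoxymethoxy)-2H-pyran-2-one (C1 as in 21) | O=C1C=C(c2ccccc2)[C@@H](c2cc(OCOC)c(Cc3c(OCOC)cc(Cl)oc3=O)c(=O)o2)c2cccc(OCOC)c21 | intermediate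
23 | 6-chloro-3-({6-[4-hydroxy-5-(methoxymethoxy)-2-phenylnaphthalen-1-yl]-4-(methoxymethoxy)-2-oxo-2H-pyran-3-yl}methyl)-4-(methoxymethoxy)-2H-pyran-2-one | COCOc1cc(Cl)oc(=O)c1Cc1c(OCOC)cc(-c2c(-c3ccccc3)cc(O)c3c(OCOC)cccc23)oc1=O | intermediate
24 | 3-({6-[4,5-bis(methoxymethoxy)-2-phenylnaphthalen-1-yl]-4-(methoxymethoxy)-2-oxo-2H-pyran-3-yl}methyl)-6-chloro-4-(methoxymethoxy)-2H-pyran-2-one | COCOc1cc(Cl)oc(=O)c1Cc1c(OCOC)cc(-c2c(-c3ccccc3)cc(OCOC)c3c(OCOC)cccc23)oc1=O | intermediate
25 | 6-[4,5-bis(methoxymethoxy)-2-phenylnaphthalen-1-yl]-3-({6-[(1S,2R)-2-hydroxy-5-(methoxymethoxy)-4-oxo-2-phenyl-1,2,3,4-tetrahydronaphthalen-1-yl]-4-(methoxymethoxy)-2-oxo-2H-pyran-3-yl}methyl)-4-(methoxymethoxy)-2H-pyran-2-one | O=C1C[C@](O)(c2ccccc2)[C@@H](c2cc(OCOC)c(Cc3c(OCOC)cc(-c4c(-c5ccccc5)cc(OCOC)c5c(OCOC)cccc45)oc3=O)c(=O)o2)c2cccc(OCOC)c21 | intermediate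
26 | wailupemycin H | O=C1C[C@](O)(c2ccccc2)[C@@H](c2cc(O)c(Cc3c(O)cc(-c4c(-c5ccccc5)cc(O)c5c(O)cccc45)oc3=O)c(=O)o2)c2cccc(O)c21 | target

**Step count**

Total: 13 steps. Longest linear sequence: 10 steps (steps 1–6, then 10–13); the linchpin branch (steps 7–9) joins at step 10.

**The three steps most likely to fail**

Step 12 (and its twin, step 10), the radical coupling. The 6-chloropyranone is an untested C(sp2) partner, the hindered β-hydroxy benzylic radical may be reduced or may bond with poor facial selectivity, and the pyranones may be sensitised by the photocatalyst. The fallback sets out from 24 (with diketone 10) and comes back at 25. The sodium enolate of 10 (NaH, THF, 0 °C) displaces chloride from 24 by polar addition–elimination at C6 to give the open-chain triketone 3-({6-[4,5-bis(methoxymethoxy)-2-phenylnaphthalen-1-yl]-4-(methoxymethoxy)-2-oxo-2H-pyran-3-yl}methyl)-6-{1-[2-acetyl-3-(methoxymethoxy)phenyl]-2-oxo-2-phenylethyl}-4-(methoxymethoxy)-2H-pyran-2-one F4. The amine catalyst of step 5 then closes the tetralone ring by aldol reaction while the acidic C4–H epimerises freely (dynamic kinetic resolution), so that both stereocentres are set in the ring closure and 25 is reached.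

Step 5, the enantioselective aldol. The ee may be low, or the aldol may dehydrate to the naphthol. The fallback sets out from 10 and comes back at 11. Achiral enamine aldolisation (pyrrolidine, AcOH, CH2Cl2, 0 °C) gives racemic 3-hydroxy-8-(methoxymethoxy)-3-phenyl-3,4-dihydronaphthalen-1(2H)-one F1, which is resolved by preparative chromatography on a chiral stationary phase into (S)-11 and (3R)-3-hydroxy-8-(methoxymethoxy)-3-phenyl-3,4-dihydronaphthalen-1(2H)-one F2. F2 is returned to F1 by catalytic KOt-Bu through retro-aldol and aldol, and recycled.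

Step 6, the benzylic bromination. HBr or Br2 may cause ring or α-keto bromination, or dehydration of the aldol. The fallback sets out from 11 and comes back at 21 (and, in the second coupling, at 25). A copper radical-relay chlorination (CuCl, 2,2'-bis(2-oxazoline), NFSI, KCl, PhCl, 50 °C), in which a sulfonimidyl radical abstracts the benzylic hydrogen and copper transfers chloride, gives (3S)-4-chloro-3-hydroxy-8-(methoxymethoxy)-3-phenyl-3,4-dihydronaphthalen-1(2H)-one F3 without any free bromine or acid. F3 then takes the place of 12 under the conditions of steps 10 and 12, where the silyl radical abstracts chlorine.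

**Further compounds**

F1 | step 5 | racemic 3-hydroxy-8-(methoxymethoxy)-3-phenyl-3,4-dihydronaphthalen-1(2H)-one | O=C1CC(O)(c2ccccc2)Cc2cccc(OCOC)c21
F2 | step 5 | (3R)-3-hydroxy-8-(methoxymethoxy)-3-phenyl-3,4-dihydronaphthalen-1(2H)-one | O=C1C[C@@](O)(c2ccccc2)Cc2cccc(OCOC)c21
F3 | step 6 | (3S)-4-chloro-3-hydroxy-8-(methoxymethoxy)-3-phenyl-3,4-dihydronaphthalen-1(2H)-one (C4 epimers) | O=C1C[C@](O)(c2ccccc2)C(Cl)c2cccc(OCOC)c21
F4 | step 12 | 3-({6-[4,5-bis(methoxymethoxy)-2-phenylnaphthalen-1-yl]-4-(methoxymethoxy)-2-oxo-2H-pyran-3-yl}methyl)-6-{1-[2-acetyl-3-(methoxymethoxy)phenyl]-2-oxo-2-phenylethyl}-4-(methoxymethoxy)-2H-pyran-2-one | CC(=O)c1c(OCOC)cccc1C(C(=O)c1ccccc1)c1cc(OCOC)c(Cc2c(OCOC)cc(-c3c(-c4ccccc4)cc(OCOC)c4c(OCOC)cccc34)oc2=O)c(=O)o1
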